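All runs are calculated for substances that don't exist; noise was put on by code.

Ash made target faster than cedar: as a share of the substrate charged, per hour and per molar of reagent, the last cedar reading gives 0.117 M⁻¹ h⁻¹ and the first ash reading 1.66 M⁻¹ h⁻¹.

all flasks: substrate 0.050 M

| charge | reagent | temperature | remark | time |
|---|---|---|---|---|
| cedar | 0.12 M | −5 °C | run made earlier |  |
| ash | 0.19 M | 28 °C | run made earlier |  |
| red | 0.250 M | −20 °C |  | 8.0 h |
| teal | 0.250 M | 40 °C |  | 8.0 h |
| green | 0.250 M | 10 °C |  | 8.0 h |

cedar run (percent of the substrate charged)

| time / h | target / % | substrate / % |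
|---|---|---|
| 0.333 | 1.6 | 100.0 |
| 0.667 | 1.4 | 97.6 |
| 1.33 | 2.4 | 97.4 |
| 4.00 | 5.6 | 93.2 |

ash run (percent of the substrate charged)

| time / min | target / % | substrate / % |
|---|---|---|
| 12.0 | 6.3 | 93.2 |
| 20.0 | 8.8 | 88.7 |
| 30.0 | 12.5 | 85.1 |
| 40.0 | 13.9 | 81.9 |

(standard deviation of a reading: 0.5 percentage points)

- the best flask by amount of target, in percent of the substrate charged; "all alike" if 1.5 percentage points covers them all (red / teal / green / all alike)
- amount of target at the end, in percent of the substrate charged, red
- amount of target at the end, in percent of the substrate charged, teal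
- amount of target at the end, in percent of the substrate charged, green



I first asked which given numbers had to be known well for red. In my reckoning the substrate charge cancels, as the answer is a percentage. Time and [reagent] enter in proportion, and both stand as set; I held [reagent] steady, the pseudo-first-order view. The cedar reading enters in proportion too, with a scatter of 0.5 percentage points on 5.6%. Temperature enters this reckoning as a power. Spread over the gap between the runs, the two rates give 8.62 K as my doubling step, the rise in temperature that doubles the rate of making target, as read from these two runs with their scatter. Red lies 1.74 such steps below cedar, and I went round twice: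

red, first round, substrate held at its charge: 6.98%

red, second round, substrate at its mean over the run: 6.74%

green, the same two rounds: 78.0%, then 47.6%

These green figures count substrate turned over, not target kept, and the last ash reading already lacks 4.20% of the charge. For teal the first round passes the whole charge, so I stopped there.

The forecast chose green: red 5.5% (4% to 7.5%), teal 6% (0% to 70%), green 28% (17% to 48%). Its red is lower than my 6.74%. It said: “I favour decay, so green is best, with wide ranges.”

Green gave the most target, 21.2%, against 6.68% in red and 1.16% in teal.

    substrate + reagent ⇌ target (K = 3.70 M⁻¹, k = 4.70 M⁻¹ h⁻¹, Ea = 53.0 kJ mol⁻¹, ΔH = −35.0 kJ mol⁻¹)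
    substrate + reagent ⇌ isomer of the product (K = 86.0 M⁻¹, k = 0.0940 M⁻¹ h⁻¹, Ea = 92.0 kJ mol⁻¹, ΔH = −5.00 kJ mol⁻¹)
    reagent ⇌ dormant form (K = 0.180, k = 5.30 h⁻¹, Ea = 101 kJ mol⁻¹, ΔH = −2.00 kJ mol⁻¹)
    reagent + target → over-reaction product (k = 11.0 M⁻¹ h⁻¹, Ea = 55.0 kJ mol⁻¹)
    (constants at 40 °C)

Green had lost 54.0% of its substrate by 8.00 h and held 32.6% as over-reaction product beside its target. The doubling step of 8.62 K had given 47.6% there, which is less than the substrate lost.

For a flask like red kept at 5 °C, the step gives 52.1%, then 38.5% on the second round. That flask lost 43.9% of its substrate and held 22.7% as target and 21.1% as over-reaction product.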